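**Retrosynthetic overview**
1. Target 22 ⇐ C7 prenylation of monoprenyl trione 20 ⇐ C1 prenylation of bicyclic trione 17; each bridgehead can take its new substituent in one position only.
2. 17 ⇐ key step: radical 8-endo cycloisomerisation of acyl tetronic acid 14. The C1–C2 bond closes the eight-membered carbocycle across the furanone and sets C1, C3 and C7.
3. 14 ⇐ C-acylation of silyl enol ether 8 with tetronate-derived acid chloride 12 (C5–C6 bond), then O-demethylation.
4. 8 ⇐ enantioselective copper–NHC conjugate addition of alkenylalane 6 to enone 4 (C4 quaternary centre); 4 ⇐ carboalumination/acylation of alkyne 1.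
5. Ring order: the furanone ring is bought (9); the eight-membered ring is formed in the radical step.

Core numbering used below (8-oxabicyclo[5.2.1]decane): C1 bridgehead (prenyl, next to lactone C9=O), C2 CH2, C3 CH(prenyl), C4 C(Me)(4-methylpent-3-enyl), C5 CH(isobutyryl), C6 ketone, C7 bridgehead (prenyl, O8), O8, C9 lactone C=O, C10 bridging ketone.

Assumption 1: C5 lies between two ketones and is configurationally labile; the (5R) epimer of the target is taken to be the thermodynamically preferred one and is reached by equilibration.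
Assumption 2: alkynes 1 and 5 are taken as purchasable catalogue compounds.

**Route**

Step 1
Reactants: 1 6-methylhept-5-en-1-yne; 2 2-methylpropanoyl chloride
Product: 4 (4E)-2,5,9-trimethyldeca-4,8-dien-3-one, via alkenylalane 3 (not isolated)
Conditions: Me3Al (2 equiv), Cp2ZrCl2 (0.2 equiv), CH2Cl2, 0 °C→rt; then 2 (3 equiv), Pd(PPh3)4 (5 mol%), THF, 0 °C→rt
Reagents that add atoms: trimethylaluminium, C[Al](C)C
Why: Negishi zirconium-catalysed carboalumination adds Me–Al syn and regioselectively across the terminal alkyne, and palladium-catalysed acylation of the alkenylalane with retention gives the (E)-enone; no stereocentre is formed.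

Step 2
Reactants: 5 5-methylhex-4-en-1-yne; 4 (4E)-2,5,9-trimethyldeca-4,8-dien-3-one
Product: 8 trimethyl{[(5S)-2,5,9-trimethyl-5-(5-methylhexa-1,4-dien-2-yl)deca-3,8-dien-3-yl]oxy}silane, via alkenylalane 6 (not isolated), via aluminium enolate 7 (not isolated)
Conditions: 5, iBu2AlH (1.0 equiv), Ni(dppp)Cl2 (3 mol%), THF, 4→22 °C; then 4, chiral sulfonate-bearing imidazolinium salt (NHC precursor, 5 mol%), CuCl2·2H2O (5 mol%), THF, −30→4 °C; then Me3SiOTf (1.5 equiv), −30 °C→rt; Et3N, pentane, filtration
Reagents that add atoms: trimethylsilyl trifluoromethanesulfonate, C[Si](C)(C)OS(=O)(=O)C(F)(F)F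
Why: Nickel-catalysed alpha-selective hydroalumination gives the 1,1-disubstituted alkenylalane, and its copper–NHC-catalysed enantioselective conjugate addition (Hoveyda type; ligand enantiomer chosen for Si-face delivery at C5 of the enone) sets the all-carbon quaternary centre as (5S), while O-silylation of the aluminium enolate fixes the enol ether regiochemistry (C3=C4).

Step 3
Reactants: 9 4-methoxyfuran-2(5H)-one
Product: 11 3-methoxy-5-oxo-2,5-dihydrofuran-2-carboxylic acid (racemic), via lithiated tetronate 10 (not isolated)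
Conditions: LiN(iPr)2 (1.05 equiv), THF, −78 °C; CO2 (g), −78→0 °C; 1 M HCl
Reagents that add atoms: carbon dioxide, O=C=O
Why: Kinetic gamma-deprotonation of the methyl tetronate at C5 followed by carboxylation of the lithiated tetronate; the new CH stereocentre is racemic and remains labile in all later intermediates until step 6.

Step 4
Reactants: 11 3-methoxy-5-oxo-2,5-dihydrofuran-2-carboxylic acid; 8 trimethyl{[(5S)-2,5,9-trimethyl-5-(5-methylhexa-1,4-dien-2-yl)deca-3,8-dien-3-yl]oxy}silane
Product: 13 5-[(3S)-3,7-dimethyl-3-(5-methylhexa-1,4-dien-2-yl)-2-(2-methylpropanoyl)oct-6-enoyl]-4-methoxyfuran-2(5H)-one (mixture at the two labile CH centres), via acid chloride 12 (not isolated)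
Conditions: 11, (COCl)2 (1.2 equiv), DMF (cat.), CH2Cl2, 0 °C→rt, evaporate; then 8, ZnCl2 (1.1 equiv), CH2Cl2–Et2O, 0 °C→rt; pH 4 buffer
Reagents that add atoms: none
Why: Lewis-acid-promoted C-acylation of a silyl enol ether by an acid chloride (Mukaiyama-type crossed Claisen) builds the 1,3-diketone at the carbon defined by the enol ether and needs no base, so the acidic alpha-hydrogen of the acyl donor is tolerated; the two new CH centres are epimerisable and left as mixtures.

Step 5
Reactants: 13 5-[(3S)-3,7-dimethyl-3-(5-methylhexa-1,4-dien-2-yl)-2-(2-methylpropanoyl)oct-6-enoyl]-4-methoxyfuran-2(5H)-one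
Product: 14 5-[(3S)-3,7-dimethyl-3-(5-methylhexa-1,4-dien-2-yl)-2-(2-methylpropanoyl)oct-6-enoyl]-4-hydroxyfuran-2(5H)-one
Conditions: LiCl (5 equiv), DMSO, 50 °C; then 1 M HCl
Reagents that add atoms: none
Why: SN2 O-demethylation of the vinylogous methyl carbonate by chloride liberates the tetronic acid; the quaternary (3S) centre is untouched and the labile CH centres stay mixtures.

Step 6
Reactants: 14 5-[(3S)-3,7-dimethyl-3-(5-methylhexa-1,4-dien-2-yl)-2-(2-methylpropanoyl)oct-6-enoyl]-4-hydroxyfuran-2(5H)-one
Product: 17 (1R,3S,4R,5R,7S)-4-methyl-3-(3-methylbut-2-en-1-yl)-4-(4-methylpent-3-en-1-yl)-5-(2-methylpropanoyl)-8-oxabicyclo[5.2.1]decane-6,9,10-trione, via dicarbonyl radical 15 (not isolated), via tertiary radical 16 (not isolated)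
Conditions: 4CzIPN (2,4,5,6-tetra(9H-carbazol-9-yl)isophthalonitrile, 2 mol%), 2,4,6-triisopropylbenzenethiol (2.0 equiv, recovered), 2,4,6-collidine (20 mol%), degassed MeCN (5 mM in 14), blue LEDs (450 nm), 25 °C
Reagents that add atoms: none
Why: Proposed new method: sub-stoichiometric collidine ionises only the tetronic acid (far more acidic than the 1,3-diketone), the excited photocatalyst oxidises this anion to the electrophilic furan-2,4-dion-3-yl radical 15, which attacks the CH2 terminus of the 1,1-disubstituted alkene in an 8-endo-trig cyclisation (C1–C2 bond) to give tertiary radical 16, and the thiol donates H to C3 while its thiyl radical is reduced back by the reduced photocatalyst, so the step is a redox-neutral isomerisation (a prematurely quenched 15 simply returns 14); the alpha-acyl CH of the furanone epimerises through its enol, so the bridgeheads close cis as (1R,7S) through the transition state that keeps the larger C4 substituent on the exo face away from the O8–C9 bridge, H is delivered to C3 from that same exo face (anti to the C4 methyl) to give (3S) with the prenyl trans to the 4-methylpentenyl chain, and C5 equilibrates to (5R); the closest known reactions are the 8-endo cyclisations of alpha-carbonyl radicals generated with Mn(OAc)3 or from alpha-bromo esters and the photoredox/thiol hydroalkylation of alkenes with 1,3-dicarbonyls.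

Step 7
Reactants: 17 (1R,3S,4R,5R,7S)-4-methyl-3-(3-methylbut-2-en-1-yl)-4-(4-methylpent-3-en-1-yl)-5-(2-methylpropanoyl)-8-oxabicyclo[5.2.1]decane-6,9,10-trione; 18 1-bromo-3-methylbut-2-ene
Product: 20 (1R,3S,4R,5R,7S)-4-methyl-1,3-bis(3-methylbut-2-en-1-yl)-4-(4-methylpent-3-en-1-yl)-5-(2-methylpropanoyl)-8-oxabicyclo[5.2.1]decane-6,9,10-trione, via dilithium dienolate 19 (not isolated)
Conditions: LiN(iPr)2 (2.1 equiv), THF, −78 °C, 45 min; 18 (1.1 equiv), −78→−30 °C; aq. NH4Cl (pH 5)
Reagents that add atoms: none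
Why: Dianion alkylation in the manner of bridgehead alkylations of polyprenylated acylphloroglucinols: the first equivalent of base parks the hindered C5 diketone as its poorly nucleophilic lithium diketonate and the second removes C1–H, which is flanked by two carbonyls not engaged in the diketonate (lactone C9 and ketone C10, both in the five-membered ring and aligned with the exo C–H bond), in preference to C7–H, whose C6 carbonyl already carries the diketonate charge, so the beta-keto lactone enolate is C-prenylated by SN2 at the one position the bicycle leaves open, giving (1R) with retention, and the mildly acidic work-up returns C5 as the (5R) epimer.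

Step 8
Reactants: 20 (1R,3S,4R,5R,7S)-4-methyl-1,3-bis(3-methylbut-2-en-1-yl)-4-(4-methylpent-3-en-1-yl)-5-(2-methylpropanoyl)-8-oxabicyclo[5.2.1]decane-6,9,10-trione; 18 1-bromo-3-methylbut-2-ene
Product: 22 (1R,3S,4R,5R,7S)-4-methyl-1,3,7-tris(3-methylbut-2-en-1-yl)-4-(4-methylpent-3-en-1-yl)-5-(2-methylpropanoyl)-8-oxabicyclo[5.2.1]decane-6,9,10-trione, via dilithium dienolate 21 (not isolated)
Conditions: LiN(iPr)2 (2.2 equiv), THF, −78→−40 °C, 1 h; 18 (1.3 equiv), −78→0 °C; aq. NH4Cl (pH 5)
Reagents that add atoms: none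
Why: Weiler-type dianion gamma-alkylation: with C1 now quaternary, two equivalents of base convert the C5/C6 diketone into its dianion by deprotonation at C7 (gamma to the diketonate, alpha to the C10 ketone and to O8), this terminal carbon is the most nucleophilic site of the dianion and is prenylated by SN2 at the only open (exo) position to give (7S) with retention, and the pH 5 work-up returns C5 as the (5R) epimer.

**Compound list**
1 | 6-methylhept-5-en-1-yne | C#CCCC=C(C)C | starting material
2 | 2-methylpropanoyl chloride | CC(C)C(=O)Cl | starting material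
3 | dimethyl[(1E)-2,6-dimethylhepta-1,5-dien-1-yl]alumane | C[Al](C)/C=C(\C)CCC=C(C)C | intermediate
4 | (4E)-2,5,9-trimethyldeca-4,8-dien-3-one | CC(C)C(=O)/C=C(\C)CCC=C(C)C | intermediate
5 | 5-methylhex-4-en-1-yne | C#CCC=C(C)C | starting material
6 | (5-methylhexa-1,4-dien-2-yl)bis(2-methylpropyl)alumane | C=C(CC=C(C)C)[Al](CC(C)C)CC(C)C | intermediate
7 | bis(2-methylpropyl)aluminium (5S)-2,5,9-trimethyl-5-(5-methylhexa-1,4-dien-2-yl)deca-3,8-dien-3-olate | CC(C)C(O[Al](CC(C)C)CC(C)C)=C[C@](C)(CCC=C(C)C)C(=C)CC=C(C)C | intermediate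
8 | trimethyl{[(5S)-2,5,9-trimethyl-5-(5-methylhexa-1,4-dien-2-yl)deca-3,8-dien-3-yl]oxy}silane (enol ether geometry not controlled) | CC(C)C(O[Si](C)(C)C)=C[C@](C)(CCC=C(C)C)C(=C)CC=C(C)C | intermediate
9 | 4-methoxyfuran-2(5H)-one | COC1=CC(=O)OC1 | starting material
10 | (3-methoxy-5-oxo-2,5-dihydrofuran-2-yl)lithium | [Li]C1OC(=O)C=C1OC | intermediate
11 | 3-methoxy-5-oxo-2,5-dihydrofuran-2-carboxylic acid (racemic) | COC1=CC(=O)OC1C(=O)O | intermediate
12 | 3-methoxy-5-oxo-2,5-dihydrofuran-2-carbonyl chloride (racemic) | COC1=CC(=O)OC1C(=O)Cl | intermediate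
13 | 5-[(3S)-3,7-dimethyl-3-(5-methylhexa-1,4-dien-2-yl)-2-(2-methylpropanoyl)oct-6-enoyl]-4-methoxyfuran-2(5H)-one (furanone C5 and chain C2 labile, mixture) | COC1=CC(=O)OC1C(=O)C(C(=O)C(C)C)[C@](C)(CCC=C(C)C)C(=C)CC=C(C)C | intermediate
14 | 5-[(3S)-3,7-dimethyl-3-(5-methylhexa-1,4-dien-2-yl)-2-(2-methylpropanoyl)oct-6-enoyl]-4-hydroxyfuran-2(5H)-one (furanone C5 and chain C2 labile, mixture) | OC1=CC(=O)OC1C(=O)C(C(=O)C(C)C)[C@](C)(CCC=C(C)C)C(=C)CC=C(C)C | intermediate
15 | C3-centred radical of the furan-2,4-dione form of 14 (spin between the lactone and ketone carbonyls) | O=C1[CH]C(=O)OC1C(=O)C(C(=O)C(C)C)[C@](C)(CCC=C(C)C)C(=C)CC=C(C)C | intermediate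
16 | tertiary C3 radical of 17 (17 lacking the C3 hydrogen; bridgeheads cis, C4 as in 17, C5 unset) | CC(C)=CCC[C@]1(C)[C](CC=C(C)C)C[C@H]2C(=O)O[C@@H](C(=O)C1C(=O)C(C)C)C2=O | intermediate
17 | (1R,3S,4R,5R,7S)-4-methyl-3-(3-methylbut-2-en-1-yl)-4-(4-methylpent-3-en-1-yl)-5-(2-methylpropanoyl)-8-oxabicyclo[5.2.1]decane-6,9,10-trione | CC(C)=CCC[C@]1(C)[C@@H](CC=C(C)C)C[C@H]2C(=O)O[C@@H](C(=O)[C@H]1C(=O)C(C)C)C2=O | intermediate
18 | 1-bromo-3-methylbut-2-ene | CC(C)=CCBr | starting material
19 | dilithium dienolate of 17 (C1=C9 lactone enolate and C5 exocyclic diketonate; C3, C4, C7 as in 17) | CC(C)=CCC[C@]1(C)[C@@H](CC=C(C)C)CC2=C(O[Li])O[C@@H](C(=O)C1=C(O[Li])C(C)C)C2=O | intermediate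
20 | (1R,3S,4R,5R,7S)-4-methyl-1,3-bis(3-methylbut-2-en-1-yl)-4-(4-methylpent-3-en-1-yl)-5-(2-methylpropanoyl)-8-oxabicyclo[5.2.1]decane-6,9,10-trione | CC(C)=CCC[C@]1(C)[C@@H](CC=C(C)C)C[C@@]2(CC=C(C)C)C(=O)O[C@@H](C(=O)[C@H]1C(=O)C(C)C)C2=O | intermediate
21 | dilithium dienolate of 20 (C7=C6 enolate and C5 exocyclic diketonate; C1, C3, C4 as in 20) | CC(C)=CCC[C@]1(C)[C@@H](CC=C(C)C)C[C@@]2(CC=C(C)C)C(=O)OC(=C(O[Li])C1=C(O[Li])C(C)C)C2=O | intermediate
22 | (1R,3S,4R,5R,7S)-4-methyl-1,3,7-tris(3-methylbut-2-en-1-yl)-4-(4-methylpent-3-en-1-yl)-5-(2-methylpropanoyl)-8-oxabicyclo[5.2.1]decane-6,9,10-trione | CC(C)=CCC[C@]1(C)[C@@H](CC=C(C)C)C[C@@]2(CC=C(C)C)C(=O)O[C@@](CC=C(C)C)(C(=O)[C@H]1C(=O)C(C)C)C2=O | target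

**Count**
Total steps: 8. Longest linear sequence: 7 (steps 1, 2, 4, 5, 6, 7, 8); step 3 is a one-step side branch.

**Steps most likely to fail, each with a fallback**

Step 6 (radical 8-endo cycloisomerisation). The photo-oxidation may be unselective and the medium-ring closure may be slow. Tertiary radical 16 is also a hex-5-enyl radical with respect to the 4-methylpent-3-enyl chain on C4, so 5-exo closure competes with H transfer; this is why the thiol is used in stoichiometric amount. The facial preferences at C4/C3 are modest, so diastereomers may form. The fallback sets out from 14 and returns to the route at 20, so it also bypasses step 7. Tetronic acid 14 is C-prenylated at the furanone 3-position under neutral palladium π-allyl conditions (Pd(PPh3)4 5 mol%, methyl 3-methylbut-2-en-1-yl carbonate 1.05 equiv, THF, 25 °C) to give 5-[(3S)-3,7-dimethyl-3-(5-methylhexa-1,4-dien-2-yl)-2-(2-methylpropanoyl)oct-6-enoyl]-4-hydroxy-3-(3-methylbut-2-en-1-yl)furan-2(5H)-one F1. Bromination (NBS, CH2Cl2, −20 °C) converts it into the non-enolisable tertiary bromide 3-bromo-5-[(3S)-3,7-dimethyl-3-(5-methylhexa-1,4-dien-2-yl)-2-(2-methylpropanoyl)oct-6-enoyl]-3-(3-methylbut-2-en-1-yl)furan-2,4(3H,5H)-dione F2. F2 is added slowly to (Me3Si)3SiH (1.3 equiv), 2,4,6-triisopropylbenzenethiol (1 equiv, polarity-reversal H-transfer catalyst) and Et3B/air in benzene at 25 °C. Bromine abstraction starts a reductive chain in which the same 8-endo closure forms the C1 quaternary centre directly, and H transfer to C3 gives 20. This replaces oxidative photogeneration of the radical by a pre-installed leaving group on a bromomalonate-type precursor and lets the H donor be varied independently.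

Step 4 (C-acylation of the hindered silyl enol ether by acid chloride 12). The nucleophilic carbon is neopentylic and 12 is labile. The fallback sets out from 8 and 12 and returns at 13. Silyl enol ether 8 is cleaved with MeLi (THF, 0 °C) to lithium (5S)-2,5,9-trimethyl-5-(5-methylhexa-1,4-dien-2-yl)deca-3,8-dien-3-olate F3. In a second flask 12 is dehydrochlorinated with iPr2NEt at −78 °C to the ketene (3-methoxy-5-oxofuran-2(5H)-ylidene)methanone F4, which is cannulated into F3. The enolate adds to the ketene carbonyl carbon and protonation gives 13. Acyl substitution is thus replaced by addition to a neutral ketene that no longer carries an acidic hydrogen.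

Step 7 (C1 bridgehead prenylation). The hindered, partly pyramidal bridgehead enolate may react sluggishly with the bulky prenyl electrophile or give O-alkylation. The fallback sets out from 17 and returns at 20. Dilithium dienolate 19 (LiN(iPr)2 2.1 equiv, THF, −78 °C) is alkylated with the smaller and more reactive allyl bromide to give (1R,3S,4R,5R,7S)-4-methyl-3-(3-methylbut-2-en-1-yl)-4-(4-methylpent-3-en-1-yl)-5-(2-methylpropanoyl)-1-(prop-2-en-1-yl)-8-oxabicyclo[5.2.1]decane-6,9,10-trione F5. The allyl group is then turned into prenyl by cross-metathesis in 2-methylbut-2-ene as solvent with second-generation Grubbs catalyst (5 mol%) at 40 °C; the trisubstituted alkenes already present only undergo degenerate exchange. If the problem is site selectivity between C1 and C7 and not reactivity, the step 6 fallback, which installs the C1 prenyl group before ring closure, removes it.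

**Further compounds**
F1 | step 6 | 5-[(3S)-3,7-dimethyl-3-(5-methylhexa-1,4-dien-2-yl)-2-(2-methylpropanoyl)oct-6-enoyl]-4-hydroxy-3-(3-methylbut-2-en-1-yl)furan-2(5H)-one | CC(C)=CCC1=C(O)C(C(=O)C(C(=O)C(C)C)[C@](C)(CCC=C(C)C)C(=C)CC=C(C)C)OC1=O
F2 | step 6 | 3-bromo-5-[(3S)-3,7-dimethyl-3-(5-methylhexa-1,4-dien-2-yl)-2-(2-methylpropanoyl)oct-6-enoyl]-3-(3-methylbut-2-en-1-yl)furan-2,4(3H,5H)-dione | CC(C)=CCC1(Br)C(=O)C(C(=O)C(C(=O)C(C)C)[C@](C)(CCC=C(C)C)C(=C)CC=C(C)C)OC1=O
F3 | step 4 | lithium (5S)-2,5,9-trimethyl-5-(5-methylhexa-1,4-dien-2-yl)deca-3,8-dien-3-olate | [Li]OC(C(C)C)=C[C@](C)(CCC=C(C)C)C(=C)CC=C(C)C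
F4 | step 4 | (3-methoxy-5-oxofuran-2(5H)-ylidene)methanone | COC1=CC(=O)OC1=C=O
F5 | step 7 | (1R,3S,4R,5R,7S)-4-methyl-3-(3-methylbut-2-en-1-yl)-4-(4-methylpent-3-en-1-yl)-5-(2-methylpropanoyl)-1-(prop-2-en-1-yl)-8-oxabicyclo[5.2.1]decane-6,9,10-trione | CC(C)=CCC[C@]1(C)[C@@H](CC=C(C)C)C[C@@]2(CC=C)C(=O)O[C@@H](C(=O)[C@H]1C(=O)C(C)C)C2=O
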